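Early in the flask, one-sided end groups have a half-life of 1.31 min against first end groups at their charge, far shorter than the 4.1 h of first end groups by step 1, so capping takes 0.0200 M of first end groups at the outset.

    first end groups + second end groups ⇌ links (K1 = 4.0 M⁻¹, k1 = 2.4 × 10⁻⁵ M⁻¹ s⁻¹)
    first end groups + one-sided end groups → capped ends (k2 = 0.0044 M⁻¹ s⁻¹)
    second end groups + protic impurity → quenched reagent (k3 = 1.3 × 10⁻⁵ M⁻¹ s⁻¹)

first end groups 2.0 M; second end groups 1.96 M; one-sided end groups 0.0200 M; protic impurity 0.400 M; time 15 h

* average number of monomer units in a chain (unreacted monomers counted as chains of one) at 15 h
* part of the first end groups that has reacted at 15 h

- each monomer carries two end groups and one-sided end groups one, which caps an end: a chain counts once for every two ends that are left, dead ends included; the units are half of the end groups of the two monomers charged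
- what has gone from first end groups into another species counts as reacted, even if it can come back
- run time (flask): 15 h

A link joins two chains into one, while capping and quenching leave the chain count untouched. The units stand at 1.98 M, half of the end groups of the two monomers charged, and chains equal units minus c(links), so dp = units/(units − c(links)). The task shrinks to c(links).

After capping, the two partners stand nearly equal, so one concentration sets the order: the forward rate is k1·c², second order. Forward alone, c(links) reaches 1.41 M and dp 3.47.

The objection is the way back: with K1, the rate vanishes at 1.38 M, below that estimate. The other root of the rate law is 2.81 M, and integrating both ways gives 1.26 M, with dp 2.75.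

A second objection is the impurity. At the start, second end groups form links 9.2 times as fast as they are quenched (forward step alone), and dividing the links above by this selectivity factor gives a rough guess of 0.137 M of second end groups lost to quenching, a guess that holds the start ratio for the whole run and sets net links against a forward-only ratio. That thins one of two nearly equal partners, so roughly 0.5 of the loss is counted against links. This reckoning commits to 1.19 M of links, dp 2.51 and c 60.7%.

The forecast gives dp 2.52 and c 60.7%, from “roughly 1.2 M links and 0.79 M first end groups”.

The simulation gives dp 2.52 and c 60.8%. Quenched reagent in this flask stands at 0.194 M after 15.0 h, more than the guess of 0.137 M. With links at 59.8% of the first end groups charged, units/(units − c(links)) gives 2.52 for this flask. The neighbour charged with 0.49 M of second end groups has 1.25 M of units and 0.360 M of links, so the same rule gives 1.41, and that neighbour's run stands at dp 1.41.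

The numbers are invented; the flask was simulated.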